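## Retrosynthetic overview

1. Target 9 ⇐ diol 8 (benzoylation of C2–OH) ⇐ racemic triol 7 (lipase acetylation at C5 selects the enantiomer).
2. 7 ⇐ endoperoxide 6 (O–O reduction unveils the cis C2/C5 oxygens) ⇐ 5 (C6 acetylation) ⇐ ketol 4 (reduction directed by C1–OH sets C6).
3. 4 ⇐ spiro-epoxy keto endoperoxide 3 (benzoate opens the oxirane at CH2, giving C1–OH and CH2OBz).
4. 3 ⇐ salicyl alcohol 1: periodate dearomatisation (oxirane) and singlet-oxygen [4+2] (peroxide bridge) in one flask; C1, C2 and C5 are fixed relative to each other here.
5. Ring order: the carbocycle is the arene of 1; the oxirane forms first and the peroxide bridge second in the same operation; both auxiliary rings are opened later (steps 2 and 5).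

Assumption: compounds 2 to 7 are racemates; each name and SMILES shows the enantiomer that ends up in the target, and the mirror-image series is removed in step 6.

Numbering used in the stereo-descriptions: C1 carries the CH2O arm, C2 is its neighbour on the alkene side (future benzoate), C3=C4 is the alkene, C5 and C6 are the future acetate carbons (C6 next to C1). In the target, C1–OH, C2–O and C5–O lie on one face; C6–O and the CH2O arm lie on the other.

## Route

Step 1
Reactants: 1 salicyl alcohol (2-(hydroxymethyl)phenol)
Product: 3 racemic spiro[2,3-dioxabicyclo[2.2.2]oct-7-ene-5,2'-oxiran]-6-one (oxirane O syn to the O–O bridge), via spiro-epoxy dienone 2 (not isolated)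
Conditions: NaIO4 (1.1 equiv), H2O/CH2Cl2 (1:5), 0 °C, 1 added over 2 h; O2, 5,10,15,20-tetraphenylporphyrin (1 mol%), hν (λ > 500 nm), same flask
Reagents that add atoms: dioxygen (reacting as singlet oxygen), O=O
Why: Proposed new method: Adler–Becker periodate oxidation of the o-hydroxybenzyl alcohol closes the oxirane and gives dienone 2, which moves into the CH2Cl2 layer and is captured there by singlet oxygen in a suprafacial [4+2] photooxygenation (so C2–O and C5–O are cis) before it can dimerise, with O2 adding on the face of the oxirane oxygen and away from the oxirane CH2 as carbon dienophiles do with this dienone; the closest known reactions are the Adler–Becker oxidation with in situ Diels–Alder trapping of spiro-epoxy cyclohexadienones and the photooxygenation of cyclic dienones such as tropone to endoperoxides.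

Step 2
Reactants: 3 racemic spiro[2,3-dioxabicyclo[2.2.2]oct-7-ene-5,2'-oxiran]-6-one
Product: 4 racemic (5-hydroxy-6-oxo-2,3-dioxabicyclo[2.2.2]oct-7-en-5-yl)methyl benzoate (5-OH syn to the O–O bridge)
Conditions: PhCO2H (3 equiv), Bu4N(O2CPh) (20 mol%), MeCN, 40 °C
Reagents that add atoms: benzoic acid, O=C(O)c1ccccc1
Why: Buffered carboxylate opening of a terminal 2,2-disubstituted epoxide, in which benzoate attacks the unhindered CH2 in an SN2 reaction so that the C1–O bond and its configuration are untouched and the tertiary alcohol and primary benzoate appear together, while the weakly basic medium should spare the endoperoxide from Kornblum–DeLaMare cleavage.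

Step 3
Reactants: 4 racemic (5-hydroxy-6-oxo-2,3-dioxabicyclo[2.2.2]oct-7-en-5-yl)methyl benzoate
Product: 5 racemic (5,6-dihydroxy-2,3-dioxabicyclo[2.2.2]oct-7-en-5-yl)methyl benzoate (5-OH syn and 6-OH anti to the O–O bridge, trans-diol)
Conditions: Me4NBH(OAc)3 (3 equiv), MeCN/AcOH (1:1), −20 °C to 0 °C
Reagents that add atoms: none
Why: Hydroxyl-directed reduction (Saksena–Evans type), in which the tertiary C1–OH exchanges onto boron and hands hydride to the neighbouring carbonyl from its own face, which is also the open face next to the O–O bridge, so the new C6–OH lies trans to C1–OH.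

Step 4
Reactants: 5 racemic (5,6-dihydroxy-2,3-dioxabicyclo[2.2.2]oct-7-en-5-yl)methyl benzoate
Product: 6 racemic (6-acetoxy-5-hydroxy-2,3-dioxabicyclo[2.2.2]oct-7-en-5-yl)methyl benzoate (same relative configuration)
Conditions: Ac2O, pyridine, 4-(dimethylamino)pyridine (5 mol%), CH2Cl2, 0 °C
Reagents that add atoms: acetic anhydride, CC(=O)OC(C)=O
Why: Standard nucleophile-catalysed acylation that acetylates the secondary C6–OH while the tertiary C1–OH is inert, under conditions cold and weakly basic enough to leave the endoperoxide intact.

Step 5
Reactants: 6 racemic (6-acetoxy-5-hydroxy-2,3-dioxabicyclo[2.2.2]oct-7-en-5-yl)methyl benzoate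
Product: 7 racemic [(1S,2S,5R,6S)-6-acetoxy-1,2,5-trihydroxycyclohex-3-en-1-yl]methyl benzoate
Conditions: thiourea (2.2 equiv), MeOH, rt
Reagents that add atoms: none
Why: Thiourea reduction of a bicyclic endoperoxide cleaves only the O–O bond, so both C–O bonds are kept and the cis-1,4 relationship of C2–OH and C5–OH (both syn to C1–OH) set in step 1 is revealed.

Step 6
Reactants: 7 racemic [(1S,2S,5R,6S)-6-acetoxy-1,2,5-trihydroxycyclohex-3-en-1-yl]methyl benzoate
Product: 8 [(1S,2S,5R,6S)-5,6-diacetoxy-1,2-dihydroxycyclohex-3-en-1-yl]methyl benzoate (single enantiomer)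
Conditions: Burkholderia cepacia lipase (Amano PS-IM), vinyl acetate, t-BuOMe, 35 °C, stopped at 50% conversion
Reagents that add atoms: vinyl acetate, C=COC(C)=O
Why: Lipase-catalysed kinetic resolution by irreversible transesterification, in which the enzyme takes only the unhindered allylic C5–OH and, by Kazlauskas' rule (C6 side large, C4 side medium), is predicted to acylate the enantiomer with the (5R) carbinol, giving 8 in at most 50% yield and leaving the mirror-image triol to be removed by chromatography.

Step 7
Reactants: 8 [(1S,2S,5R,6S)-5,6-diacetoxy-1,2-dihydroxycyclohex-3-en-1-yl]methyl benzoate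
Product: 9 [(1S,2S,5R,6S)-5,6-diacetoxy-2-(benzoyloxy)-1-hydroxycyclohex-3-en-1-yl]methyl benzoate
Conditions: BzCl (1.5 equiv), pyridine, 4-(dimethylamino)pyridine (10 mol%), CH2Cl2, 0 °C to rt
Reagents that add atoms: benzoyl chloride, O=C(Cl)c1ccccc1
Why: Nucleophile-catalysed benzoylation of the one remaining secondary alcohol at C2, the tertiary C1–OH being too hindered to react, completes the target without touching any stereocentre.

## Compound list

1 | salicyl alcohol, 2-(hydroxymethyl)phenol | OCc1ccccc1O | starting material
2 | racemic 1-oxaspiro[2.5]octa-5,7-dien-4-one (not isolated) | C1=CC=C[C@@]2(CO2)C1=O | intermediate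
3 | racemic spiro[2,3-dioxabicyclo[2.2.2]oct-7-ene-5,2'-oxiran]-6-one, oxirane O syn to the O–O bridge | O3[C@@H]1C=C[C@H](O3)[C@@]4(CO4)C1=O | intermediate
4 | racemic (5-hydroxy-6-oxo-2,3-dioxabicyclo[2.2.2]oct-7-en-5-yl)methyl benzoate, 5-OH syn to the O–O bridge | O3[C@@H]1C=C[C@H](O3)[C@@](O)(COC(=O)c2ccccc2)C1=O | intermediate
5 | racemic (5,6-dihydroxy-2,3-dioxabicyclo[2.2.2]oct-7-en-5-yl)methyl benzoate, 5-OH syn and 6-OH anti to the O–O bridge | O3[C@@H]1C=C[C@H](O3)[C@@](O)(COC(=O)c2ccccc2)[C@H]1O | intermediate
6 | racemic (6-acetoxy-5-hydroxy-2,3-dioxabicyclo[2.2.2]oct-7-en-5-yl)methyl benzoate, 5-OH syn and 6-OAc anti to the O–O bridge | O3[C@@H]1C=C[C@H](O3)[C@@](O)(COC(=O)c2ccccc2)[C@H]1OC(C)=O | intermediate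
7 | racemic [(1S,2S,5R,6S)-6-acetoxy-1,2,5-trihydroxycyclohex-3-en-1-yl]methyl benzoate | O[C@@H]1C=C[C@H](O)[C@@](O)(COC(=O)c2ccccc2)[C@H]1OC(C)=O | intermediate
8 | [(1S,2S,5R,6S)-5,6-diacetoxy-1,2-dihydroxycyclohex-3-en-1-yl]methyl benzoate | CC(=O)O[C@@H]1C=C[C@H](O)[C@@](O)(COC(=O)c2ccccc2)[C@H]1OC(C)=O | intermediate
9 | [(1S,2S,5R,6S)-5,6-diacetoxy-2-(benzoyloxy)-1-hydroxycyclohex-3-en-1-yl]methyl benzoate | CC(=O)O[C@@H]1C=C[C@H](OC(=O)c2ccccc2)[C@@](O)(COC(=O)c2ccccc2)[C@H]1OC(C)=O | target

## Step count and risks

Total step count: 7. Longest linear sequence: 7 (fully linear from 1).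

The three steps most likely to fail:

**Step 1** (one-flask dearomatisation and photooxygenation). The risks are Diels–Alder dimerisation of 2, slow uptake of singlet oxygen by an electron-poor dienone, and the wrong facial sense. The fallback sets out from 1 and comes back at 6; it takes the carbonyl out before the cycloaddition. Compound 1 is oxidised with NaIO4 as before but in the dark, and the cold extract is reduced at once (NaBH4, CeCl3·7H2O, MeOH, −40 °C) to racemic 1-oxaspiro[2.5]octa-5,7-dien-4-ol F1. Hydride is expected to enter past the oxirane oxygen, so the hydroxyl ends up anti to it. F1 has no enone and cannot dimerise; it is acid-labile and is handled cold. Acetylation (Ac2O, pyridine, 0 °C) gives 1-oxaspiro[2.5]octa-5,7-dien-4-yl acetate F2, an electron-rich 5,6-trans-dioxygenated cyclohexa-1,3-diene of the kind that takes up singlet oxygen anti to the acyloxy group. Photooxygenation (O2, 5,10,15,20-tetraphenylporphyrin, hν, CH2Cl2, −20 °C) gives spiro[2,3-dioxabicyclo[2.2.2]oct-7-ene-5,2'-oxiran]-6-yl acetate F3. Opening its oxirane with PhCO2H and Bu4N(O2CPh) as in step 2 gives 6.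

**Step 2** (benzoate opening of an oxirane that sits next to a ketone and an endoperoxide). The risks are Kornblum–DeLaMare fragmentation through the C–H between the carbonyl and the O–O bridge, and α-ketol shift of the product. The fallback sets out from 3 and comes back at 5; it reduces first and opens second. Luche reduction of 3 (NaBH4, CeCl3·7H2O, MeOH, −78 °C) should deliver hydride from the face flanked by the oxirane oxygen and the O–O bridge, because the other face is screened by the oxirane CH2 and the etheno bridge. This gives spiro[2,3-dioxabicyclo[2.2.2]oct-7-ene-5,2'-oxiran]-6-ol F4 with the hydroxyl anti to the peroxide bridge. With the carbonyl gone, the oxirane of F4 can be opened with PhCO2H and Bu4N(O2CPh) under more forcing conditions (50 °C) to give 5 directly. Compound 4 and the directed reduction are bypassed, so this is also a second, substrate-controlled way to set C6.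

**Step 6** (enzymatic resolution). The risks are low enantioselectivity, the opposite enantiopreference, or slow turnover on a crowded triol. The fallback sets out from 7 and comes back at 8. The enantiomers of 7 are separated by preparative chromatography on a chiral stationary phase (amylose tris(3,5-dimethylphenylcarbamate), supercritical CO2/MeOH). The (1S,2S,5R,6S) enantiomer is then acetylated chemically at C5 (AcCl, 2,4,6-collidine, CH2Cl2, −78 °C), relying on the steric difference between C5–OH and the neopentyl-type C2–OH; this gives 8 without any new intermediate. If the lipase merely shows the opposite preference, the unreacted triol from step 6 is the wanted enantiomer and is taken through the same chemical acetylation. In either case the absolute configuration is confirmed by comparing the optical rotation of 9 with that of the natural product.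

## Further compounds

F1 | step 1 | racemic 1-oxaspiro[2.5]octa-5,7-dien-4-ol, OH anti to the oxirane O | C1=CC=C[C@@]2(CO2)[C@H]1O
F2 | step 1 | racemic 1-oxaspiro[2.5]octa-5,7-dien-4-yl acetate, OAc anti to the oxirane O | C1=CC=C[C@@]2(CO2)[C@H]1OC(C)=O
F3 | step 1 | racemic spiro[2,3-dioxabicyclo[2.2.2]oct-7-ene-5,2'-oxiran]-6-yl acetate, oxirane O syn and OAc anti to the O–O bridge | O3[C@@H]1C=C[C@H](O3)[C@@]4(CO4)[C@H]1OC(C)=O
F4 | step 2 | racemic spiro[2,3-dioxabicyclo[2.2.2]oct-7-ene-5,2'-oxiran]-6-ol, oxirane O syn and OH anti to the O–O bridge | O3[C@@H]1C=C[C@H](O3)[C@@]4(CO4)[C@H]1O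
F0 | step 6 | none | none
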